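# Proposed total synthesis of CNP0110626.2 by anionic acetylenic oxy-Cope ring expansion

## The problem

The target is a 5,10-seco-clerodane: a cyclodeca-1(10),2,4-triene whose ring atoms are called C1–C10 here (clerodane numbering: C4 carries the carboxyl C18, C5 the acetoxymethyl C19, C8 the methyl C17, C9 the methyl C20 and the 2-(furan-3-yl)ethyl chain C11–C16). The ten-membered carbocycle must hold a conjugated triene with one E double bond (C1=C10) and two ring-cis double bonds (C2=C3 and the tetrasubstituted C4=C5). Any end-to-end closure therefore fights entropy, transannular strain and oligomerisation, and the finished triene is a 6π array that can close thermally across C5/C10. The only stereocentres, C8 (tertiary) and the adjacent quaternary C9, lie in the flexible saturated arc; they cannot be controlled once the medium ring exists and must be set beforehand in a rigid ring, where C8 can direct C9. On C4=C5 the carboxyl and the acetoxymethyl group are cis: a free C19 hydroxyl would lactonise onto C18, so C19 has to arrive already acetylated and C18 must be unmasked last under non-hydrolytic conditions. The 3-alkylfuran excludes strong acid, electrophilic oxidants and singlet oxygen, the allylic acetate excludes hydroxide and long contact with Pd(0), and the triene excludes heat. The enabling feature is that C5 and C10 stand 1,6 across the ring: the saturated arc C6–C7–C8–C9 together with C5 and C10 is a latent cyclohexane that carries both stereocentres, and the unsaturated arc C1–C2–C3–C4 consists of two two-carbon units (C1–C2 on C10, C3–C4 on C5) joined at C2–C3. With C5 at the oxidation level of a ketone enol, the ring is the [3,3] product of a 1-ethynyl-2-vinylcyclohexanolate, and the C5 oxygen that drives the shift later becomes the leaving group through which C19 is introduced.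

## Retrosynthesis

**19 to 18.** No skeletal bond is cut; the C18 acid of target 19 is masked as the 2-(trimethylsilyl)ethyl ester 18. A methyl ester would need hydroxide (the acetate goes first), a tert-butyl ester acid (furan, triene), an allyl ester Pd(0) in the presence of a second allylic ester. Fluoride-induced fragmentation asks only for a cold, non-hydrolytic last step.

**18 to 17.** The C5–C19 bond is cut, giving the trienyl triflate 17 and (acetoxymethyl)zinc bromide. A tetrasubstituted alkene of defined geometry is most safely taken from the enol triflate of a β-keto ester, whose geometry is that of the chelated enolate. The alternative cut C4–C18 at this stage would need a C4 ketone, which the ring expansion cannot deliver. C19 enters at its final oxidation level and already acetylated, so no free hydroxyl ever faces C18. The coupling must go with retention at ambient temperature.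

**17 to 15 to 14.** No C–C bond is cut between 17 and 15: 17 is the O-triflate of the dienolate 16 of keto ester 15. This enolisation creates C2=C3 and C4=C5 together and is a funnel on which every C3=C4 isomer and tautomer of 15 converges. 15 is traced to the α-iodo dienone 14 by cutting C4–C18 (alkoxycarbonylation of the alkenyl iodide). The precursor 14 has no triene and is thermally robust.

**14 to 11 (key disconnection).** The C2–C3 bond is cut and C5–C10 is re-formed on paper: 14 is the iodine-trapped allenolate 13 that results from the [3,3] shift of the potassium alkoxide 12 of carbinol 11. Against the all-alkene version (a vinyl group on C5), the alkyne supplies the missing unsaturation: C3=C4 of the allenolate is later transposed to C2=C3 by enolisation, so no late dehydrogenation is needed. The precursor 11 is a plain cyclohexanol with no medium ring and no geometric alkene. Of its four stereocentres only C8 and C9 matter; the other two are erased. The forward reaction must give the E C1=C10 bond and must outrun loss of acetylide.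

**11 to 10 to 8.** C4–C5 is cut (ethynyl Grignard addition to ketone 10) and then C1–C10 (α-vinylation of the regio-defined silyl enol ether 8). Neither new centre needs control. The vinyl group must be placed on the more hindered α-carbon, which only the conjugate-addition enolate can address regiospecifically.

**8 to 4 plus 6.** C9–C11 is cut: copper-catalysed 1,4-addition of the Grignard reagent 7 (from bromide 6) to (R)-3,4-dimethylcyclohex-2-enone 4. This is the one place where C8 controls C9, addition anti to the C8 methyl giving the cis-dimethyl pattern. Cutting C9–C20 instead (methyl cuprate on a 3-furylethyl enone) would give the wrong diastereomer.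

**4 to 3 to 1; 6 to 5.** Enone 4 is the conjugated, enantioenriched isomer of the β,γ-enone 3, itself the Birch/hydrolysis product (via enol ether 2) of 3,4-dimethylanisole 1; no C–C bond is made. Bromide 6 comes from 2-(furan-3-yl)ethanol 5.

## Roads not taken

**Alternative 1:** (the obvious one) Cut C3–C4 and close the ring end to end, for example by intramolecular Stille coupling of the acyclic stannyl dienyl iodo-enoate A1. Ring-closing metathesis at C2=C3 or a Nozaki–Hiyama–Kishi closure are variants of the same idea. The forward step must fold an E,Z-diene and a tetrasubstituted alkene into a ten-membered ring, against the entropy of a nine-atom tether, developing transannular strain and competing dimerisation. A1 itself needs the C8/C9 pair built in an acyclic setting without a ring to relay C8 to C9, plus separate stereodefined syntheses of a Z-vinylstannane and a tetrasubstituted iodo-enoate. In the chosen plan the ring is formed by reorganising σ bonds inside a six-centre transition state, with no end-to-end entropy cost, and the E geometry is a consequence of that transition state.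

**Alternative 2:** Form no ring bond at the end but break C5–C10: photochemical conrotatory 6π ring opening of the cis-fused clerodane-type 1,3-diene A2 (or the thermal disrotatory opening of its trans-fused isomer). This is the biomimetic route. A2 requires a complete decalin with two extra stereocentres (quaternary C5 and C10) that are built only to be destroyed. The two conrotatory senses lead to the (1(10)E,4Z) and (1(10)Z,4E) trienes with no evident bias. The triene product absorbs where the diene does and is open to E/Z isomerisation, hydrogen shifts and thermal re-closure, and the furan is exposed to light. The chosen plan reaches the same C5/C10 relationship from the opposite side and needs only a monocyclic precursor.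

**Alternative 3:** Cut C2=C3 as a Ramberg–Bäcklund retron: ring contraction of the eleven-membered bis-allylic sulfone A3, made by double S-alkylation of a bis-allylic dihalide and oxidation. The larger sulfide ring closes more easily, but the acyclic dihalide again needs the C8/C9 pair and both substituted alkenes made separately. Sulfide oxidation has to spare the furan. α-Halogenation must choose between C2, C3 and the vinylogous positions of the enoate, and the hydroxide/halogen conditions attack the acetate. The Z geometry of the new C2=C3 bond is not secured. In the chosen plan C2=C3 arises by enolisation under ring control, without sulfur and without strong base in the presence of the acetate.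

Key step: step 7

**Assumptions (remarks on the chemistry):**
- The (1(10)E,2Z,4Z)-triene of 17, 18 and 19 is taken to resist 6π-electrocyclisation below about 40 °C, as the existence of the target as an isolable compound implies; steps 9–11 are therefore run at or below ambient temperature.
- The conformers of the (E)-cyclodecene unit are taken to interconvert or to be fixed by C8/C9, since the target SMILES defines no planar chirality.
- 2-(Furan-3-yl)ethanol 5 is taken as a catalogue compound.

## Steps

Step 1
Reactants: 1 3,4-dimethylanisole
Product: 3 3,4-dimethylcyclohex-3-en-1-one, via 1-methoxy-4,5-dimethylcyclohexa-1,4-diene 2 (not isolated)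
Conditions: Li, NH3(l), t-BuOH, THF, −78 to −33 °C; then (CO2H)2, MeOH/H2O, rt
Reagents that add atoms: water, O
Why: Birch reduction leaves the methoxy- and methyl-bearing carbons on the two double bonds (2); mild oxalic acid hydrolysis of the enol ether should give the β,γ-unsaturated ketone without conjugating the tetrasubstituted alkene.

Step 2
Reactants: 3 3,4-dimethylcyclohex-3-en-1-one
Product: 4 (R)-3,4-dimethylcyclohex-2-en-1-one
Conditions: 9-amino(9-deoxy)epi-cinchona primary amine (10 mol%), carboxylic acid co-catalyst, toluene, rt
Reagents that add atoms: none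
Why: Catalytic enantioselective β,γ-to-α,β isomerisation of a cyclohex-3-enone by iminium/dienamine proton-transfer catalysis; the protonated quinuclidine of the catalyst delivers the proton to one face of C4 of the dienamine and so sets C4 (the later C8), the catalyst pseudo-enantiomer that leads to (R) being chosen in a first run.

Step 3
Reactants: 5 2-(furan-3-yl)ethan-1-ol
Product: 6 3-(2-bromoethyl)furan
Conditions: CBr4, PPh3, CH2Cl2, 0 °C
Reagents that add atoms: carbon tetrabromide, BrC(Br)(Br)Br
Why: Appel bromination of a primary alcohol under neutral conditions that the furan tolerates.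

Step 4
Reactants: 6 3-(2-bromoethyl)furan; 4 (R)-3,4-dimethylcyclohex-2-en-1-one
Product: 8 trimethyl({(3S,4R)-3-[2-(furan-3-yl)ethyl]-3,4-dimethylcyclohex-1-en-1-yl}oxy)silane, via [2-(furan-3-yl)ethyl]magnesium bromide 7 (not isolated)
Conditions: Mg, THF; then CuBr·SMe2 (10 mol%), TMSCl, DMPU, THF, −78 °C, add 4; Et3N, pentane work-up
Reagents that add atoms: chlorotrimethylsilane, C[Si](C)(C)Cl
Why: Copper-catalysed, TMSCl-accelerated 1,4-addition of Grignard reagent 7; the C4 methyl shields one face of the half-chair enone, so the chain should enter anti to it and set the quaternary centre (the later C9) with the two methyls cis, and the enolate is trapped as the regio-defined silyl enol ether.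

Step 5
Reactants: 8 trimethyl({(3S,4R)-3-[2-(furan-3-yl)ethyl]-3,4-dimethylcyclohex-1-en-1-yl}oxy)silane
Product: 10 (3S,4R)-2-ethenyl-3-[2-(furan-3-yl)ethyl]-3,4-dimethylcyclohexan-1-one (both C2 epimers), via tributylstannyl enolate 9 (not isolated)
Conditions: CH2=CHBr (1 M in THF), Bu3SnF, Pd2(dba)3/P(t-Bu)3 (cat.), toluene, 70 °C, sealed tube
Reagents that add atoms: bromoethene, C=CBr
Why: Pd-catalysed α-alkenylation of a silyl enol ether through its tin enolate 9 (Si-to-Sn exchange, transmetallation to vinyl-Pd-Br, reductive elimination) is regiospecific for C2 and base-free, so the β,γ-unsaturated ketone should not be conjugated; the quaternary C3 leaves the C-bound Pd enolate without a β-hydrogen, and the C2 configuration is irrelevant because step 7 erases it.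

Step 6
Reactants: 10 (3S,4R)-2-ethenyl-3-[2-(furan-3-yl)ethyl]-3,4-dimethylcyclohexan-1-one
Product: 11 (3S,4R)-2-ethenyl-1-ethynyl-3-[2-(furan-3-yl)ethyl]-3,4-dimethylcyclohexan-1-ol (mixture of C1/C2 diastereomers)
Conditions: HC≡CMgBr (0.5 M in THF), LaCl3·2LiCl, THF, 0 °C; aq NH4Cl
Reagents that add atoms: ethynylmagnesium bromide, C#C[Mg]Br
Why: 1,2-Addition of the acetylide to the ketone, with the lanthanum salt raising carbonyl electrophilicity and suppressing enolisation at the doubly activated C2–H; every diastereomer is usable because C1 and C2 both become sp2 in step 7.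

Step 7
Reactants: 11 (3S,4R)-2-ethenyl-1-ethynyl-3-[2-(furan-3-yl)ethyl]-3,4-dimethylcyclohexan-1-ol
Product: 14 (2E,5E,7S,8R)-7-[2-(furan-3-yl)ethyl]-2-iodo-7,8-dimethylcyclodeca-2,5-dien-1-one, via potassium alkoxide 12 (not isolated), via potassium allenolate 13 (not isolated)
Conditions: KHMDS (1.05 equiv), 18-crown-6, THF, 0 °C to rt (to 50 °C if needed); then cannulated into I2, THF, −78 °C, dark; aq Na2S2O3
Reagents that add atoms: iodine, II
Why: The potassium alkoxide 12 undergoes an anionic acetylenic oxy-Cope rearrangement: in the array C3≡C4–C5(O−)–C10–C1=C2 the σ bond C5–C10 breaks as the σ bond C2–C3 forms, which enlarges the cyclohexane by four atoms to the ten-membered allenolate 13. The closest known reactions are the anionic oxy-Cope ring expansion of 1,2-divinylcyclohexanols to (E)-cyclodec-5-enones and the oxy-Cope ring expansion of 1-alkynyl-2-vinylcycloalkanols to cycloalka-2,5-dienones. The ten-membered ring is thus closed not end to end but by a [3,3] sigmatropic ring enlargement through a chair-like six-centre transition state, driven by the change from alkoxide to delocalised allenolate. No stereocentre is formed; C5 and C10 are erased, so all diastereomers of 11 should converge on one product, and C8 and C9 are not touched. The C1=C10 geometry is set in the transition state: the vinyl rotamer with the quaternary C9 pseudo-equatorial (H-10, not C9, eclipsing C1=C2) avoids A1,3 strain and leads to the E alkene from either C10 epimer. The allenolate is then iodinated at its central carbon C4, in the plane of the C3 substituents and anti to the ring residue C2; the C3=C4 geometry so formed is of no consequence because step 9 erases it. The selectivities needed are [3,3] shift over retro-ethynylation of the tertiary propargylic alkoxide, favoured by the dissociated potassium/crown ion pair at the lowest workable temperature, and C-iodination ahead of proton shuffling, secured by inverse addition to iodine at −78 °C.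

Step 8
Reactants: 14 (2E,5E,7S,8R)-7-[2-(furan-3-yl)ethyl]-2-iodo-7,8-dimethylcyclodeca-2,5-dien-1-one
Product: 15 2-(trimethylsilyl)ethyl (1E,4E,6S,7R)-6-[2-(furan-3-yl)ethyl]-6,7-dimethyl-10-oxocyclodeca-1,4-diene-1-carboxylate
Conditions: CO (3 bar), PdCl2(PPh3)2 (5 mol%), Me3SiCH2CH2OH (10 equiv), i-Pr2NEt, THF, rt to 40 °C
Reagents that add atoms: carbon monoxide, [C-]#[O+]; 2-(trimethylsilyl)ethanol, C[Si](C)(C)CCO
Why: Pd-catalysed alkoxycarbonylation of an α-iodo enone (oxidative addition, CO insertion, alcoholysis of the acyl-Pd) installs C18 as the fluoride-labile ester; the large excess of alcohol and the CO pressure should keep ester formation ahead of transannular acyl-palladation of C1=C10, and the keto form of 15 contains no triene.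

Step 9
Reactants: 15 2-(trimethylsilyl)ethyl (1E,4E,6S,7R)-6-[2-(furan-3-yl)ethyl]-6,7-dimethyl-10-oxocyclodeca-1,4-diene-1-carboxylate
Product: 17 2-(trimethylsilyl)ethyl (1Z,2Z,4E,6S,7R)-6-[2-(furan-3-yl)ethyl]-6,7-dimethyl-10-[(trifluoromethanesulfonyl)oxy]cyclodeca-1(10),2,4-triene-1-carboxylate, via sodium dienolate 16 (not isolated)
Conditions: NaH, Et2O, 0 °C; then Tf2O, −78 to 0 °C
Reagents that add atoms: trifluoromethanesulfonic anhydride, O=S(=O)(OS(=O)(=O)C(F)(F)F)C(F)(F)F
Why: The C2 protons (clerodane numbering) are γ to both carbonyls and allylic to the E alkene, so NaH should give the chelated β-keto ester dienolate 16, on which both C3=C4 isomers and all tautomers of 15 converge; O-sulfonylation of the ketone oxygen in the sodium chelate places the triflate cis to the ester (ring-cis C4=C5), and the new C2=C3 bond is expected Z because a second E double bond is not readily accommodated in the conjugated ten-membered ring.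

Step 10
Reactants: 17 2-(trimethylsilyl)ethyl (1Z,2Z,4E,6S,7R)-6-[2-(furan-3-yl)ethyl]-6,7-dimethyl-10-[(trifluoromethanesulfonyl)oxy]cyclodeca-1(10),2,4-triene-1-carboxylate
Product: 18 2-(trimethylsilyl)ethyl (1Z,2Z,4E,6S,7R)-10-(acetoxymethyl)-6-[2-(furan-3-yl)ethyl]-6,7-dimethylcyclodeca-1(10),2,4-triene-1-carboxylate
Conditions: AcOCH2ZnBr (from BrCH2OAc, Zn, LiCl, THF), Pd(PPh3)4 (5 mol%), THF, 0 °C to rt
Reagents that add atoms: (acetoxymethyl)zinc bromide, CC(=O)OC[Zn]Br (made from bromomethyl acetate, CC(=O)OCBr, and zinc)
Why: Negishi coupling of the electron-poor alkenyl triflate with the α-acyloxyalkylzinc reagent should proceed with retention at C5, so the acetoxymethyl group ends cis to the ester; C19 enters already acetylated, which avoids a free hydroxyl that would lactonise onto C18, and ambient temperature limits contact of Pd(0) with the new hindered allylic acetate.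

Step 11
Reactants: 18 2-(trimethylsilyl)ethyl (1Z,2Z,4E,6S,7R)-10-(acetoxymethyl)-6-[2-(furan-3-yl)ethyl]-6,7-dimethylcyclodeca-1(10),2,4-triene-1-carboxylate
Product: 19 (1Z,2Z,4E,6S,7R)-10-(acetoxymethyl)-6-[2-(furan-3-yl)ethyl]-6,7-dimethylcyclodeca-1(10),2,4-triene-1-carboxylic acid (target)
Conditions: TASF, DMF, 0 °C; pH 4 phosphate buffer
Reagents that add atoms: none
Why: Fluoride attacks silicon and the ester fragments to carboxylate, ethene and fluorotrimethylsilane (β-elimination); the anhydrous, non-hydrolytic conditions at 0 °C should leave the primary acetate, the furan and the triene untouched.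

## Compound list

1 | 3,4-dimethylanisole | COc1ccc(C)c(C)c1 | starting material
2 | 1-methoxy-4,5-dimethylcyclohexa-1,4-diene | COC1=CCC(C)=C(C)C1 | intermediate (not isolated)
3 | 3,4-dimethylcyclohex-3-en-1-one | CC1=C(C)CC(=O)CC1 | intermediate
4 | (R)-3,4-dimethylcyclohex-2-en-1-one | C[C@@H]1CCC(=O)C=C1C | intermediate
5 | 2-(furan-3-yl)ethan-1-ol | OCCc1ccoc1 | starting material
6 | 3-(2-bromoethyl)furan | BrCCc1ccoc1 | intermediate
7 | [2-(furan-3-yl)ethyl]magnesium bromide | Br[Mg]CCc1ccoc1 | intermediate (not isolated)
8 | trimethyl({(3S,4R)-3-[2-(furan-3-yl)ethyl]-3,4-dimethylcyclohex-1-en-1-yl}oxy)silane | C[Si](C)(C)OC1=C[C@@](C)(CCc2ccoc2)[C@H](C)CC1 | intermediate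
9 | tributyl({(3S,4R)-3-[2-(furan-3-yl)ethyl]-3,4-dimethylcyclohex-1-en-1-yl}oxy)stannane (tin enolate) | CCCC[Sn](CCCC)(CCCC)OC1=C[C@@](C)(CCc2ccoc2)[C@H](C)CC1 | intermediate (not isolated)
10 | (3S,4R)-2-ethenyl-3-[2-(furan-3-yl)ethyl]-3,4-dimethylcyclohexan-1-one, both C2 epimers (C2 left undefined on purpose) | O=C1C(C=C)[C@@](C)(CCc2ccoc2)[C@H](C)CC1 | intermediate
11 | (3S,4R)-2-ethenyl-1-ethynyl-3-[2-(furan-3-yl)ethyl]-3,4-dimethylcyclohexan-1-ol, C1/C2 diastereomers (left undefined on purpose) | OC1(C#C)C(C=C)[C@@](C)(CCc2ccoc2)[C@H](C)CC1 | intermediate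
12 | potassium (3S,4R)-2-ethenyl-1-ethynyl-3-[2-(furan-3-yl)ethyl]-3,4-dimethylcyclohexan-1-olate | [K+].[O-]C1(C#C)C(C=C)[C@@](C)(CCc2ccoc2)[C@H](C)CC1 | intermediate (not isolated)
13 | potassium (5E,7S,8R)-7-[2-(furan-3-yl)ethyl]-7,8-dimethylcyclodeca-1,2,5-trien-1-olate (allenolate) | [K+].[O-]C1=C=CC/C=C/[C@@](C)(CCc2ccoc2)[C@H](C)CC1 | intermediate (not isolated)
14 | (2E,5E,7S,8R)-7-[2-(furan-3-yl)ethyl]-2-iodo-7,8-dimethylcyclodeca-2,5-dien-1-one | O=C1/C(I)=C\C/C=C/[C@@](C)(CCc2ccoc2)[C@H](C)CC1 | intermediate
15 | 2-(trimethylsilyl)ethyl (1E,4E,6S,7R)-6-[2-(furan-3-yl)ethyl]-6,7-dimethyl-10-oxocyclodeca-1,4-diene-1-carboxylate | O=C1/C(C(=O)OCC[Si](C)(C)C)=C\C/C=C/[C@@](C)(CCc2ccoc2)[C@H](C)CC1 | intermediate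
16 | sodium (1Z,3Z,5E,7S,8R)-7-[2-(furan-3-yl)ethyl]-7,8-dimethyl-2-{[2-(trimethylsilyl)ethoxy]carbonyl}cyclodeca-1,3,5-trien-1-olate | [Na+].[O-]/C1=C(C(=O)OCC[Si](C)(C)C)/C=C\C=C\[C@@](C)(CCc2ccoc2)[C@H](C)CC1 | intermediate (not isolated)
17 | 2-(trimethylsilyl)ethyl (1Z,2Z,4E,6S,7R)-6-[2-(furan-3-yl)ethyl]-6,7-dimethyl-10-[(trifluoromethanesulfonyl)oxy]cyclodeca-1(10),2,4-triene-1-carboxylate | FC(F)(F)S(=O)(=O)O/C1=C(C(=O)OCC[Si](C)(C)C)/C=C\C=C\[C@@](C)(CCc2ccoc2)[C@H](C)CC1 | intermediate
18 | 2-(trimethylsilyl)ethyl (1Z,2Z,4E,6S,7R)-10-(acetoxymethyl)-6-[2-(furan-3-yl)ethyl]-6,7-dimethylcyclodeca-1(10),2,4-triene-1-carboxylate | CC(=O)OC/C1=C(C(=O)OCC[Si](C)(C)C)/C=C\C=C\[C@@](C)(CCc2ccoc2)[C@H](C)CC1 | intermediate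
19 | (1Z,2Z,4E,6S,7R)-10-(acetoxymethyl)-6-[2-(furan-3-yl)ethyl]-6,7-dimethylcyclodeca-1(10),2,4-triene-1-carboxylic acid | CC(=O)OC/C1=C(C(=O)O)/C=C\C=C\[C@@](C)(CCc2ccoc2)[C@H](C)CC1 | target

## Step count and risks

Total steps: 11. Longest linear sequence: 10 steps (1, 3, 4, 8, 10, 11, 14, 15, 17, 18, 19); step 3 is the only step off the main line.

**Step 7 (key step).** The most likely failure is loss of acetylide from the tertiary propargylic alkoxide (retro-ethynylation back to 10) competing with the [3,3] shift, because the unstrained cyclohexane gives the rearrangement no strain release. The second is proton transfer within the allenolate before the iodine quench, which would give isomeric dienolates and a mixture of iodides. The fallback sets out from 10 and returns to 14 through the fully alkene-based ring expansion. Vinylmagnesium bromide (LaCl3·2LiCl, THF) would give (3S,4R)-1,2-diethenyl-3-[2-(furan-3-yl)ethyl]-3,4-dimethylcyclohexan-1-ol F1. Its potassium alkoxide (KH, 18-crown-6, THF) should undergo the classical anionic oxy-Cope ring expansion, and the enolate is quenched with PhSeCl to give (5E,7S,8R)-7-[2-(furan-3-yl)ethyl]-7,8-dimethyl-2-(phenylselanyl)cyclodec-5-en-1-one F2. Oxidation (H2O2, pyridine, CH2Cl2, 0 °C) and selenoxide syn-elimination towards C3 gives (2Z,5E,7S,8R)-7-[2-(furan-3-yl)ethyl]-7,8-dimethylcyclodeca-2,5-dien-1-one F3 (the 2E isomer would serve equally). α-Iodination (I2, pyridine, CH2Cl2) leads back to 14. If the rearrangement works and only the iodine quench fails, 13 is quenched into acetic acid at −78 °C to give F3 directly, which is iodinated in the same way.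

**Step 5.** Transmetallation and reductive elimination at the neopentyl carbon next to the quaternary centre may be slow, so that protodestannylation to the parent ketone wins; the α-vinyl ketone may also drift into conjugation with the carbonyl. The fallback sets out from 8 and returns to 10 by a polar two-step vinylation. MeLi (THF, 0 °C) liberates the lithium enolate. Aldol addition to 2-(phenylselanyl)acetaldehyde at −78 °C would give (3S,4R)-3-[2-(furan-3-yl)ethyl]-2-[1-hydroxy-2-(phenylselanyl)ethyl]-3,4-dimethylcyclohexan-1-one F4. MsCl/Et3N then effects the anti-elimination of the hydroxyl and selanyl groups to the terminal vinyl group of 10.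

**Step 10.** The chelated, ester-stabilised zinc reagent may transmetallate slowly, so that reduction of the triflate or ionisation of the product's allylic acetate by Pd(0) intervenes. The fallback sets out from 17 and returns to 18 by bringing C19 in as carbon monoxide. Reductive carbonylation (CO, Bu3SnH added slowly, Pd(PPh3)4, THF, rt to 40 °C) would give 2-(trimethylsilyl)ethyl (1Z,2Z,4E,6S,7R)-10-formyl-6-[2-(furan-3-yl)ethyl]-6,7-dimethylcyclodeca-1(10),2,4-triene-1-carboxylate F5. Reduction of the aldehyde with DIBAL-H (1 equiv, CH2Cl2, −78 °C) and acetylation of the aluminium alkoxide in the same flask (Ac2O, pyridine, DMAP, −78 to −20 °C) gives 18 before the alkoxide can lactonise.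

**Step 2.** With a tetrasubstituted β,γ-alkene the conjugated enone is favoured less than usual, so conversion may stall, and reversible dienamine formation from the product may erode the enantiomeric purity at C4. The fallback cannot set out from a numbered compound of the route, because the stereocentre is then made before the ring: it starts from propanal and methyl vinyl ketone and returns at 4. Diarylprolinol silyl ether-catalysed Michael addition would give (R)-2-methyl-5-oxohexanal F6. Intramolecular aldol condensation (LiOH, i-PrOH) gives (R)-4-methylcyclohex-2-en-1-one F7. Me2CuLi/TMSCl (THF, −78 °C) adds methyl anti to the C4 methyl and gives trimethyl{[(3S,4R)-3,4-dimethylcyclohex-1-en-1-yl]oxy}silane F8. Saegusa–Ito oxidation (Pd(OAc)2, MeCN) restores the enone as 4.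

## Further compounds

F1 | step 7 | (3S,4R)-1,2-diethenyl-3-[2-(furan-3-yl)ethyl]-3,4-dimethylcyclohexan-1-ol (C1/C2 diastereomers) | OC1(C=C)C(C=C)[C@@](C)(CCc2ccoc2)[C@H](C)CC1
F2 | step 7 | (5E,7S,8R)-7-[2-(furan-3-yl)ethyl]-7,8-dimethyl-2-(phenylselanyl)cyclodec-5-en-1-one (C2 epimers) | O=C1C([Se]c2ccccc2)CC/C=C/[C@@](C)(CCc3ccoc3)[C@H](C)CC1
F3 | step 7 | (2Z,5E,7S,8R)-7-[2-(furan-3-yl)ethyl]-7,8-dimethylcyclodeca-2,5-dien-1-one | O=C1/C=C\C/C=C/[C@@](C)(CCc2ccoc2)[C@H](C)CC1
F4 | step 5 | (3S,4R)-3-[2-(furan-3-yl)ethyl]-2-[1-hydroxy-2-(phenylselanyl)ethyl]-3,4-dimethylcyclohexan-1-one (diastereomers) | O=C1C(C(O)C[Se]c2ccccc2)[C@@](C)(CCc3ccoc3)[C@H](C)CC1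
F5 | step 10 | 2-(trimethylsilyl)ethyl (1Z,2Z,4E,6S,7R)-10-formyl-6-[2-(furan-3-yl)ethyl]-6,7-dimethylcyclodeca-1(10),2,4-triene-1-carboxylate | O=C/C1=C(C(=O)OCC[Si](C)(C)C)/C=C\C=C\[C@@](C)(CCc2ccoc2)[C@H](C)CC1
F6 | step 2 | (R)-2-methyl-5-oxohexanal | C[C@H](CCC(C)=O)C=O
F7 | step 2 | (R)-4-methylcyclohex-2-en-1-one | C[C@@H]1CCC(=O)C=C1
F8 | step 2 | trimethyl{[(3S,4R)-3,4-dimethylcyclohex-1-en-1-yl]oxy}silane | C[Si](C)(C)OC1=C[C@@H](C)[C@H](C)CC1
A1 | alternative 1 | 2-(trimethylsilyl)ethyl (2E,6R,7S,8E,10Z)-3-(acetoxymethyl)-7-[2-(furan-3-yl)ethyl]-2-iodo-6,7-dimethyl-11-(tributylstannyl)undeca-2,8,10-trienoate | CC(=O)OC/C(=C(/I)C(=O)OCC[Si](C)(C)C)CC[C@@H](C)[C@](C)(CCc1ccoc1)/C=C/C=C\[Sn](CCCC)(CCCC)CCCC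
A2 | alternative 2 | cis-fused 8a-(acetoxymethyl)-5-[2-(furan-3-yl)ethyl]-5,6-dimethyl-4a,5,6,7,8,8a-hexahydronaphthalene-1-carboxylic acid (clerodane C5/C10 cis; C19, H-10, C17 and C20 on one face) | CC(=O)OC[C@@]12CC[C@@H](C)[C@](C)(CCc3ccoc3)[C@@H]1C=CC=C2C(=O)O
A3 | alternative 3 | 2-(trimethylsilyl)ethyl (3E,7R,8S,9E)-4-(acetoxymethyl)-8-[2-(furan-3-yl)ethyl]-7,8-dimethyl-1,1-dioxo-1λ6-thiacycloundeca-3,9-diene-3-carboxylate | CC(=O)OC/C1=C(C(=O)OCC[Si](C)(C)C)/CS(=O)(=O)C/C=C/[C@@](C)(CCc2ccoc2)[C@H](C)CC1
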